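**Retrosynthetic overview**
- Target 37 ⇒ C11–C3′ bond by Negishi coupling of a C11 zinc reagent with bromopyranone 34 (from methyl acetoacetate and malonyl dichloride); the formate comes from a tertiary benzoate, and the 3-OH from oxidation/LiBH(s-Bu)3 inversion of the 3-epi alcohol 23.
- 23 ⇒ epoxy diene allylsilane 22 by one cation–olefin cascade forming C4–C5 and C9–C10; rings A and B are closed together in that step, and the pyranone ring is built separately.
- Feature used: the cis C5–C10 fusion of rings A/B with 5-H, 10-CH3 and 4-CH3 on one face and C11 on the other, together with the C8=C12 exocyclic methylene. This is the pattern of an all-chair anti addition across a Z C5=C10 olefin that ends at C9 of an allylsilane.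
- 22 ⇒ neryl acetate (C6, C5, C10, C1–C4, Z olefin in place), tert-butyl acetate, methyl acetoacetate (C7, C8, C9, C11) and Me3SiCH2MgCl. The (3R,4R)-epoxide is made by direct Shi epoxidation of the E C3=C4 olefin, because a dihydroxylation/mesylate closure would invert C3 and put the C4 side chain cis to C2, which folds to the wrong C4 configuration.

Key step: step 14

Remark: locants C1–C10 are the decalin carbons (C3 carbinol, C4 quaternary, C5/C10 ring fusion, C9 bearing C11, C12 the exocyclic CH2 on C8) and are also used for the open-chain precursors; primed locants are the pyranone atoms; CIP descriptors in decalin names refer to these locants; neryl acetate, the commercial acetate of nerol, is taken as the starting material.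

Step 1
Reactants: 1 neryl acetate
Product: 2 (2Z,6E)-8-hydroxy-3,7-dimethylocta-2,6-dien-1-yl acetate
Conditions: SeO2 (0.3 equiv), t-BuOOH (3 equiv), salicylic acid (0.1 equiv), CH2Cl2, rt
Reagents that add atoms: tert-butyl hydroperoxide, CC(C)(C)OO (oxygen relayed by SeO2, O=[Se]=O)
Why: Riley allylic oxidation (ene reaction, then 2,3-sigmatropic shift) should hydroxylate the E methyl of the electron-rich terminal olefin, the other olefin being deactivated by the allylic acetate.

Step 2
Reactants: 2 (2Z,6E)-8-hydroxy-3,7-dimethylocta-2,6-dien-1-yl acetate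
Product: 3 (2Z,6E)-8-bromo-3,7-dimethylocta-2,6-dien-1-yl acetate
Conditions: CBr4, PPh3, CH2Cl2, 0 °C
Reagents that add atoms: carbon tetrabromide, BrC(Br)(Br)Br
Why: Appel bromination displaces the primary allylic oxyphosphonium by SN2, so both olefin geometries are kept.

Step 3
Reactants: 3 (2Z,6E)-8-bromo-3,7-dimethylocta-2,6-dien-1-yl acetate; 4 tert-butyl acetate
Product: 6 tert-butyl (4E,8Z)-10-acetoxy-4,8-dimethyldeca-4,8-dienoate, via lithium enolate 5 (not isolated)
Conditions: LiN(i-Pr)2, THF, −78 °C; then 3, DMPU, −78 → −40 °C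
Reagents that add atoms: lithium diisopropylamide, [Li+].CC(C)[N-]C(C)C (lithium of 5 only)
Why: Ester enolate alkylation: SN2 of the lithium enolate on the primary allylic bromide at −78 °C should outrun Claisen attack on the acetate.

Step 4
Reactants: 6 tert-butyl (4E,8Z)-10-acetoxy-4,8-dimethyldeca-4,8-dienoate
Product: 7 (2Z,6E)-3,7,10-trimethylundeca-2,6-diene-1,10-diol
Conditions: MeLi (5 equiv), Et2O/THF, −78 → 0 °C; then H2O
Reagents that add atoms: methyllithium, [Li]C
Why: Double addition of MeLi to the tert-butyl ester builds the dimethylcarbinol, and the same reagent cleaves the acetate.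

Step 5
Reactants: 7 (2Z,6E)-3,7,10-trimethylundeca-2,6-diene-1,10-diol
Product: 9 (2Z,6E)-3,7,10-trimethylundeca-2,6-diene-1,10-diyl dibenzoate, via dilithium dialkoxide 8 (not isolated)
Conditions: n-BuLi (2.1 equiv), THF, −78 °C; then BzCl (2.3 equiv), −78 → 0 °C
Reagents that add atoms: benzoyl chloride, O=C(Cl)c1ccccc1; n-butyllithium, [Li]CCCC (lithium of 8 only)
Why: Acylation of lithium alkoxides benzoylates the tertiary oxygen, which is sluggish as the neutral alcohol, and puts a deactivating benzoate next to the Z olefin.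

Step 6
Reactants: 9 (2Z,6E)-3,7,10-trimethylundeca-2,6-diene-1,10-diyl dibenzoate
Product: 10 (2Z)-5-[(2R,3R)-3-(3-benzoyloxy-3-methylbutyl)-3-methyloxiran-2-yl]-3-methylpent-2-en-1-yl benzoate
Conditions: 1,2:4,5-di-O-isopropylidene-β-D-erythro-2,3-hexodiulo-2,6-pyranose (0.3 equiv), KHSO5 (as 2KHSO5·KHSO4·K2SO4), K2CO3, Bu4NHSO4, MeCN/CH2(OMe)2/aq. Na2B4O7 buffer, 0 °C
Reagents that add atoms: potassium peroxymonosulfate, [K+].[O-]S(=O)(=O)OO
Why: Shi asymmetric epoxidation: the dioxirane of the D-fructose-derived ketone should oxidise only the electron-rich E C3=C4 olefin (the Z olefin carries the allylic benzoate) through a spiro transition state, giving the (3R,4R)-epoxide with the E geometry retained, so that the 4-CH3 stays cis to C2.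

Step 7
Reactants: 10 (2Z)-5-[(2R,3R)-3-(3-benzoyloxy-3-methylbutyl)-3-methyloxiran-2-yl]-3-methylpent-2-en-1-yl benzoate
Product: 11 4-[(2R,3R)-3-[(3Z)-5-hydroxy-3-methylpent-3-en-1-yl]-2-methyloxiran-2-yl]-2-methylbutan-2-yl benzoate
Conditions: K2CO3 (0.5 equiv), MeOH, 0 °C → rt
Reagents that add atoms: none
Why: Base-catalysed transesterification removes the unhindered primary allylic benzoate, while the tertiary benzoate and the trisubstituted epoxide are inert to methoxide at this temperature.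

Step 8
Reactants: 11 4-[(2R,3R)-3-[(3Z)-5-hydroxy-3-methylpent-3-en-1-yl]-2-methyloxiran-2-yl]-2-methylbutan-2-yl benzoate
Product: 13 4-[(2R,3R)-3-[(3Z)-5-bromo-3-methylpent-3-en-1-yl]-2-methyloxiran-2-yl]-2-methylbutan-2-yl benzoate, via allylic mesylate 12 (not isolated)
Conditions: MsCl, Et3N, THF, −45 °C; then LiBr, THF, −45 → 0 °C
Reagents that add atoms: lithium bromide, [Li+].[Br-]; methanesulfonyl chloride, CS(=O)(=O)Cl (in 12 only)
Why: Mesylation followed by SN2 displacement with bromide at low temperature keeps the Z geometry and the acid-sensitive epoxide.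

Step 9
Reactants: 13 4-[(2R,3R)-3-[(3Z)-5-bromo-3-methylpent-3-en-1-yl]-2-methyloxiran-2-yl]-2-methylbutan-2-yl benzoate; 14 methyl acetoacetate
Product: 16 methyl (6Z)-9-[(2R,3R)-3-(3-benzoyloxy-3-methylbutyl)-3-methyloxiran-2-yl]-7-methyl-3-oxonon-6-enoate, via acetoacetate dianion 15 (not isolated)
Conditions: 14 (1.5 equiv), NaH, THF, 0 °C; n-BuLi, 0 °C; then 13, 0 °C; then H2O
Reagents that add atoms: sodium hydride, [Na+].[H-], n-butyllithium, [Li]CCCC (metals of 15 only)
Why: Weiler γ-alkylation: the more basic terminal carbanion of the dianion attacks the allylic bromide by SN2 and forms C6–C7.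

Step 10
Reactants: 16 methyl (6Z)-9-[(2R,3R)-3-(3-benzoyloxy-3-methylbutyl)-3-methyloxiran-2-yl]-7-methyl-3-oxonon-6-enoate
Product: 18 methyl (2Z,6Z)-9-[(2R,3R)-3-(3-benzoyloxy-3-methylbutyl)-3-methyloxiran-2-yl]-7-methyl-3-(trifluoromethanesulfonyloxy)nona-2,6-dienoate, via sodium enolate 17 (not isolated)
Conditions: NaH, THF, 0 °C; then PhNTf2, 0 °C → rt
Reagents that add atoms: N-phenylbis(trifluoromethanesulfonimide), O=S(=O)(N(c1ccccc1)S(=O)(=O)C(F)(F)F)C(F)(F)F; sodium hydride, [Na+].[H-] (sodium of 17 only)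
Why: O-sulfonylation of the chelated sodium enolate: chelation between the enolate oxygen and the ester carbonyl fixes the Z geometry (triflate cis to the ester), and the neutral triflating agent spares the epoxide.

Step 11
Reactants: 18 methyl (2Z,6Z)-9-[(2R,3R)-3-(3-benzoyloxy-3-methylbutyl)-3-methyloxiran-2-yl]-7-methyl-3-(trifluoromethanesulfonyloxy)nona-2,6-dienoate; 19 (trimethylsilyl)methylmagnesium chloride
Product: 20 methyl (2Z,6Z)-9-[(2R,3R)-3-(3-benzoyloxy-3-methylbutyl)-3-methyloxiran-2-yl]-7-methyl-3-[(trimethylsilyl)methyl]nona-2,6-dienoate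
Conditions: 19 (1.5 equiv), Pd(PPh3)4 (5 mol %), THF, 0 °C → rt
Reagents that add atoms: none
Why: Kumada–Corriu coupling: oxidative addition of zerovalent palladium into the vinyl triflate, transmetalation and reductive elimination go with retention, so CH2SiMe3 ends cis to the ester, that is C11 trans to C7.

Step 12
Reactants: 20 methyl (2Z,6Z)-9-[(2R,3R)-3-(3-benzoyloxy-3-methylbutyl)-3-methyloxiran-2-yl]-7-methyl-3-[(trimethylsilyl)methyl]nona-2,6-dienoate
Product: 21 4-[(2R,3R)-3-[(3Z,7Z)-9-hydroxy-3-methyl-7-[(trimethylsilyl)methyl]nona-3,7-dien-1-yl]-2-methyloxiran-2-yl]-2-methylbutan-2-yl benzoate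
Conditions: i-Bu2AlH (2.2 equiv), CH2Cl2, −78 °C; aq. potassium sodium tartrate
Reagents that add atoms: none
Why: 1,2-Reduction of the methyl enoate with i-Bu2AlH at −78 °C should give the allylic alcohol, the tertiary benzoate (hindered on the alkoxy side, as with tert-butyl esters) and the trisubstituted epoxide reacting much more slowly.

Step 13
Reactants: 21 4-[(2R,3R)-3-[(3Z,7Z)-9-hydroxy-3-methyl-7-[(trimethylsilyl)methyl]nona-3,7-dien-1-yl]-2-methyloxiran-2-yl]-2-methylbutan-2-yl benzoate
Product: 22 tert-butyldiphenylsilyl ether of 21 (cyclisation precursor: (3R,4R)-epoxide, Z C5=C10, C11 trans to C7 across C8=C9)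
Conditions: t-BuPh2SiCl, imidazole, CH2Cl2, 0 °C → rt
Reagents that add atoms: tert-butyl(chloro)diphenylsilane, CC(C)(C)[Si](Cl)(c1ccccc1)c1ccccc1
Why: Silylation of the primary alcohol gives a bulky, weakly basic ether that should neither bind the Lewis acid strongly nor ionise at allylic C11 in the next step.

Step 14
Reactants: 22 tert-butyldiphenylsilyl ether of 21
Product: 23 (3R,4R,5R,9S,10R)-4-(3-benzoyloxy-3-methylbutyl)-9-[(tert-butyldiphenylsilyloxy)methyl]-4,10-dimethyl-8-methylidene-cis-decalin-3-ol (3-OH equatorial and cis to the 4-CH3; the 3-epimer of the target carbinol)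
Conditions: MeAlCl2 (2.5 equiv), CH2Cl2, −78 °C, 30 min; then Et3N, MeOH/H2O
Reagents that add atoms: none
Why: MeAlCl2 binds the epoxide oxygen and weakens the C4–O bond, C5 of the Z C5=C10 olefin attacks C4 from the rear, the developing C10 cation is taken on the opposite olefin face by C9 of the allylsilane, and the β-silyl cation at C8 loses Me3Si to chloride to leave the C8=C12 methylene. The closest known reaction type is the Lewis acid-promoted epoxy-polyene bicyclisation with an allylsilane terminator (Stork–Eschenmoser anti addition). Ring A closes 6-endo with respect to both the epoxide and the olefin through a chair with the C3–O bond equatorial, the 4-CH3 axial and the C4 side chain equatorial; ring B closes 6-endo-trig through a second chair with the C8=C9 bond inside the ring. C4 is set by inversion at the (R)-epoxide carbon, C5 and C10 by anti addition across the Z olefin (5-H and 10-CH3 cis, both syn to the axial 4-CH3), and C9 by the allylsilane geometry (C11 trans to C7, hence equatorial and anti to the 10-CH3), while C3 is carried over from the epoxide. The step needs a concerted anti addition at the Z olefin and epoxide opening at C4 only: the strongly nucleophilic allylsilane, the low temperature and the chair–chair folding favour the former, the tertiary C4 the latter, and the non-nucleophilic benzoate and bulky silyl ether keep both oxygens from trapping C4 or ionising C11.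

Step 15
Reactants: 23 3-epi alcohol
Product: 24 (4R,5R,9S,10R)-4-(3-benzoyloxy-3-methylbutyl)-9-[(tert-butyldiphenylsilyloxy)methyl]-4,10-dimethyl-8-methylidene-cis-decalin-3-one
Conditions: Dess–Martin periodinane, NaHCO3, CH2Cl2, rt
Reagents that add atoms: none
Why: Dess–Martin oxidation converts the hindered secondary alcohol into the ketone under buffered, non-acidic conditions that leave the exocyclic olefin in place.

Step 16
Reactants: 24 C3 ketone
Product: 25 (3S,4R,5R,9S,10R)-4-(3-benzoyloxy-3-methylbutyl)-9-[(tert-butyldiphenylsilyloxy)methyl]-4,10-dimethyl-8-methylidene-cis-decalin-3-ol (3-OH axial, trans to the 4-CH3)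
Conditions: LiBH(s-Bu)3, THF, −78 °C; then H2O
Reagents that add atoms: none
Why: Bulky-hydride reduction: LiBH(s-Bu)3 should attack the C3 carbonyl along the equatorial path, the axial path being blocked by the axial C5–C6 bond on the same face, which gives the axial alcohol with the C3 configuration of the target.

Step 17
Reactants: 25 axial 3-alcohol silyl ether
Product: 26 (3S,4R,5R,9S,10R)-4-(3-benzoyloxy-3-methylbutyl)-9-(hydroxymethyl)-4,10-dimethyl-8-methylidene-cis-decalin-3-ol
Conditions: Bu4NF, THF, 0 °C → rt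
Reagents that add atoms: none
Why: Fluoride-induced desilylation frees the primary C11 hydroxyl, and the tertiary benzoate is stable to fluoride.

Step 18
Reactants: 26 C3,C11 diol
Product: 27 (3S,4R,5R,9S,10R)-4-(3-benzoyloxy-3-methylbutyl)-9-(iodomethyl)-4,10-dimethyl-8-methylidene-cis-decalin-3-ol
Conditions: I2, PPh3, imidazole, toluene/MeCN, rt → 50 °C
Reagents that add atoms: iodine, II
Why: Garegg–Samuelsson (Appel-type) iodination is selective for the primary hydroxyl, because the axial C3 hydroxyl next to the quaternary C4 cannot be displaced by SN2.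

Step 19
Reactants: 27 C11 iodide
Product: 28 3-O-triethylsilyl ether of 27
Conditions: Et3SiOTf, 2,6-lutidine, CH2Cl2, −78 → 0 °C
Reagents that add atoms: triethylsilyl trifluoromethanesulfonate, CC[Si](CC)(CC)OS(=O)(=O)C(F)(F)F
Why: Silylation with the silyl triflate protects the hindered axial hydroxyl, so that only the tertiary oxygen is free for the later formylation.

Step 20
Reactants: 28 3-O-triethylsilyl ether of 27
Product: 29 (3S,4R,5R,9S,10R)-4-(3-hydroxy-3-methylbutyl)-9-(iodomethyl)-4,10-dimethyl-8-methylidene-3-(triethylsilyloxy)-cis-decalin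
Conditions: i-Bu2AlH (4 equiv), CH2Cl2, −78 → 0 °C; aq. potassium sodium tartrate
Reagents that add atoms: none
Why: Reductive cleavage of the benzoate with excess i-Bu2AlH at 0 °C frees the tertiary alcohol, and the primary iodide and the silyl ether are inert to this hydride.

Step 21
Reactants: 29 tertiary alcohol
Product: 30 (3S,4R,5R,9S,10R)-4-(3-formyloxy-3-methylbutyl)-9-(iodomethyl)-4,10-dimethyl-8-methylidene-3-(triethylsilyloxy)-cis-decalin
Conditions: acetic formic anhydride, pyridine, 4-(dimethylamino)pyridine (cat.), CH2Cl2, 0 °C → rt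
Reagents that add atoms: acetic formic anhydride, CC(=O)OC=O
Why: Formylation with the mixed anhydride transfers the more electrophilic formyl group, which is small enough to acylate the tertiary alcohol, the only free hydroxyl.

Step 22
Reactants: 14 methyl acetoacetate; 31 malonyl dichloride
Product: 32 methyl 4-hydroxy-2-methyl-6-oxo-6H-pyran-3-carboxylate
Conditions: CH2Cl2, 0 °C → reflux (HCl evolves)
Reagents that add atoms: none
Why: Pyranone synthesis by condensation of a β-keto ester with malonyl dichloride: C-acylation at the α-carbon of 14 and lactonisation through the enol oxygen give the 4-hydroxy-2-pyranone with the ester at C5′ and the methyl at C6′.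

Step 23
Reactants: 32 methyl 4-hydroxy-2-methyl-6-oxo-6H-pyran-3-carboxylate
Product: 33 methyl 6-methoxy-2-methyl-4-oxo-4H-pyran-3-carboxylate
Conditions: MeOTf, 2,6-di-tert-butyl-4-methylpyridine, CH2Cl2, rt
Reagents that add atoms: methyl trifluoromethanesulfonate, COS(=O)(=O)C(F)(F)F
Why: O-methylation of the neutral 4-hydroxy-2-pyranone with a hard methylating agent goes to the lactone carbonyl oxygen, the most basic site, and loss of the hydroxyl proton from the pyrylium gives the 2-methoxy-4-pyranone.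

Step 24
Reactants: 33 methyl 6-methoxy-2-methyl-4-oxo-4H-pyran-3-carboxylate
Product: 34 methyl 5-bromo-6-methoxy-2-methyl-4-oxo-4H-pyran-3-carboxylate
Conditions: N-bromosuccinimide, MeCN, 0 °C → rt
Reagents that add atoms: N-bromosuccinimide, O=C1CCC(=O)N1Br
Why: Electrophilic bromination takes the only free ring carbon, the nucleophilic α-position of the vinylogous ester between C2′ and C4′.

Step 25
Reactants: 30 formate iodide; 34 methyl 5-bromo-6-methoxy-2-methyl-4-oxo-4H-pyran-3-carboxylate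
Product: 36 methyl 5-{[(3S,4R,5R,9S,10S)-4-(3-formyloxy-3-methylbutyl)-4,10-dimethyl-8-methylidene-3-(triethylsilyloxy)-cis-decalin-9-yl]methyl}-6-methoxy-2-methyl-4-oxo-4H-pyran-3-carboxylate, via alkylzinc iodide 35 (not isolated)
Conditions: Zn dust (activated), LiCl, THF, 40 °C; then 34, Pd(OAc)2 (5 mol %), SPhos (10 mol %), THF, rt → 50 °C
Reagents that add atoms: zinc, [Zn] (in 35 only)
Why: Negishi coupling: LiCl-assisted zinc insertion into the primary iodide and palladium-catalysed sp3–sp2 coupling with the bromopyranone form C11–C3′, the alkylzinc tolerating the formate, the methyl ester and the pyranone.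

Step 26
Reactants: 36 coupled triethylsilyl ether
Product: 37 methyl 5-{[(3S,4R,5R,9S,10S)-4-(3-formyloxy-3-methylbutyl)-3-hydroxy-4,10-dimethyl-8-methylidene-cis-decalin-9-yl]methyl}-6-methoxy-2-methyl-4-oxo-4H-pyran-3-carboxylate (CNP0292250.1)
Conditions: HF·pyridine, pyridine, THF, 0 °C → rt
Reagents that add atoms: none
Why: Buffered fluoride desilylation frees the axial 3-OH under weakly acidic conditions that the tertiary formate, the methoxypyranone and the exocyclic olefin should survive.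

**Compound list**
1 | neryl acetate, (2Z)-3,7-dimethylocta-2,6-dien-1-yl acetate | CC(C)=CCC/C(C)=C\COC(C)=O | starting material
2 | (2Z,6E)-8-hydroxy-3,7-dimethylocta-2,6-dien-1-yl acetate | OC/C(C)=C/CC/C(C)=C\COC(C)=O | intermediate
3 | (2Z,6E)-8-bromo-3,7-dimethylocta-2,6-dien-1-yl acetate | BrC/C(C)=C/CC/C(C)=C\COC(C)=O | intermediate
4 | tert-butyl acetate | CC(=O)OC(C)(C)C | starting material
5 | lithium enolate of tert-butyl acetate | [Li+].C=C([O-])OC(C)(C)C | intermediate (not isolated)
6 | tert-butyl (4E,8Z)-10-acetoxy-4,8-dimethyldeca-4,8-dienoate | CC(C)(C)OC(=O)CC/C(C)=C/CC/C(C)=C\COC(C)=O | intermediate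
7 | (2Z,6E)-3,7,10-trimethylundeca-2,6-diene-1,10-diol | CC(C)(O)CC/C(C)=C/CC/C(C)=C\CO | intermediate
8 | dilithium 1,10-dialkoxide of 7 | [Li+].[Li+].CC(C)([O-])CC/C(C)=C/CC/C(C)=C\C[O-] | intermediate (not isolated)
9 | (2Z,6E)-3,7,10-trimethylundeca-2,6-diene-1,10-diyl dibenzoate | CC(C)(OC(=O)c1ccccc1)CC/C(C)=C/CC/C(C)=C\COC(=O)c1ccccc1 | intermediate
10 | (2Z)-5-[(2R,3R)-3-(3-benzoyloxy-3-methylbutyl)-3-methyloxiran-2-yl]-3-methylpent-2-en-1-yl benzoate | O=C(OC/C=C(/C)CC[C@H]1O[C@]1(C)CCC(C)(C)OC(=O)c1ccccc1)c1ccccc1 | intermediate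
11 | 4-[(2R,3R)-3-[(3Z)-5-hydroxy-3-methylpent-3-en-1-yl]-2-methyloxiran-2-yl]-2-methylbutan-2-yl benzoate | OC/C=C(/C)CC[C@H]1O[C@]1(C)CCC(C)(C)OC(=O)c1ccccc1 | intermediate
12 | methanesulfonate of 11 | CS(=O)(=O)OC/C=C(/C)CC[C@H]1O[C@]1(C)CCC(C)(C)OC(=O)c1ccccc1 | intermediate (not isolated)
13 | 4-[(2R,3R)-3-[(3Z)-5-bromo-3-methylpent-3-en-1-yl]-2-methyloxiran-2-yl]-2-methylbutan-2-yl benzoate | BrC/C=C(/C)CC[C@H]1O[C@]1(C)CCC(C)(C)OC(=O)c1ccccc1 | intermediate
14 | methyl acetoacetate (methyl 3-oxobutanoate) | COC(=O)CC(C)=O | starting material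
15 | sodium lithium dianion of methyl acetoacetate | [Na+].[Li+].[CH2-]C(=O)[CH-]C(=O)OC | intermediate (not isolated)
16 | methyl (6Z)-9-[(2R,3R)-3-(3-benzoyloxy-3-methylbutyl)-3-methyloxiran-2-yl]-7-methyl-3-oxonon-6-enoate | COC(=O)CC(=O)CC/C=C(/C)CC[C@H]1O[C@]1(C)CCC(C)(C)OC(=O)c1ccccc1 | intermediate
17 | sodium (2Z)-enolate of 16 | [Na+].COC(=O)/C=C(\[O-])CC/C=C(/C)CC[C@H]1O[C@]1(C)CCC(C)(C)OC(=O)c1ccccc1 | intermediate (not isolated)
18 | methyl (2Z,6Z)-9-[(2R,3R)-3-(3-benzoyloxy-3-methylbutyl)-3-methyloxiran-2-yl]-7-methyl-3-(trifluoromethanesulfonyloxy)nona-2,6-dienoate | COC(=O)/C=C(\OS(=O)(=O)C(F)(F)F)CC/C=C(/C)CC[C@H]1O[C@]1(C)CCC(C)(C)OC(=O)c1ccccc1 | intermediate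
19 | (trimethylsilyl)methylmagnesium chloride | C[Si](C)(C)C[Mg]Cl | starting material
20 | methyl (2Z,6Z)-9-[(2R,3R)-3-(3-benzoyloxy-3-methylbutyl)-3-methyloxiran-2-yl]-7-methyl-3-[(trimethylsilyl)methyl]nona-2,6-dienoate | COC(=O)/C=C(\C[Si](C)(C)C)CC/C=C(/C)CC[C@H]1O[C@]1(C)CCC(C)(C)OC(=O)c1ccccc1 | intermediate
21 | 4-[(2R,3R)-3-[(3Z,7Z)-9-hydroxy-3-methyl-7-[(trimethylsilyl)methyl]nona-3,7-dien-1-yl]-2-methyloxiran-2-yl]-2-methylbutan-2-yl benzoate | OC/C=C(\C[Si](C)(C)C)CC/C=C(/C)CC[C@H]1O[C@]1(C)CCC(C)(C)OC(=O)c1ccccc1 | intermediate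
22 | tert-butyldiphenylsilyl ether of 21 (cyclisation precursor) | CC(C)(C)[Si](c1ccccc1)(c1ccccc1)OC/C=C(\C[Si](C)(C)C)CC/C=C(/C)CC[C@H]1O[C@]1(C)CCC(C)(C)OC(=O)c1ccccc1 | intermediate
23 | (3R,4R,5R,9S,10R)-4-(3-benzoyloxy-3-methylbutyl)-9-[(tert-butyldiphenylsilyloxy)methyl]-4,10-dimethyl-8-methylidene-cis-decalin-3-ol (3-OH equatorial, cis to 4-CH3; 5-H, 4-CH3, 10-CH3, 9-H on one face) | C=C1CC[C@H]2[C@@](C)(CCC(C)(C)OC(=O)c3ccccc3)[C@H](O)CC[C@@]2(C)[C@H]1CO[Si](c1ccccc1)(c1ccccc1)C(C)(C)C | intermediate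
24 | (4R,5R,9S,10R)-4-(3-benzoyloxy-3-methylbutyl)-9-[(tert-butyldiphenylsilyloxy)methyl]-4,10-dimethyl-8-methylidene-cis-decalin-3-one | C=C1CC[C@H]2[C@@](C)(CCC(C)(C)OC(=O)c3ccccc3)C(=O)CC[C@@]2(C)[C@H]1CO[Si](c1ccccc1)(c1ccccc1)C(C)(C)C | intermediate
25 | (3S,4R,5R,9S,10R)-4-(3-benzoyloxy-3-methylbutyl)-9-[(tert-butyldiphenylsilyloxy)methyl]-4,10-dimethyl-8-methylidene-cis-decalin-3-ol (3-OH axial, trans to 4-CH3) | C=C1CC[C@H]2[C@@](C)(CCC(C)(C)OC(=O)c3ccccc3)[C@@H](O)CC[C@@]2(C)[C@H]1CO[Si](c1ccccc1)(c1ccccc1)C(C)(C)C | intermediate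
26 | (3S,4R,5R,9S,10R)-4-(3-benzoyloxy-3-methylbutyl)-9-(hydroxymethyl)-4,10-dimethyl-8-methylidene-cis-decalin-3-ol | C=C1CC[C@H]2[C@@](C)(CCC(C)(C)OC(=O)c3ccccc3)[C@@H](O)CC[C@@]2(C)[C@H]1CO | intermediate
27 | (3S,4R,5R,9S,10R)-4-(3-benzoyloxy-3-methylbutyl)-9-(iodomethyl)-4,10-dimethyl-8-methylidene-cis-decalin-3-ol | C=C1CC[C@H]2[C@@](C)(CCC(C)(C)OC(=O)c3ccccc3)[C@@H](O)CC[C@@]2(C)[C@H]1CI | intermediate
28 | 3-O-triethylsilyl ether of 27 | C=C1CC[C@H]2[C@@](C)(CCC(C)(C)OC(=O)c3ccccc3)[C@@H](O[Si](CC)(CC)CC)CC[C@@]2(C)[C@H]1CI | intermediate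
29 | (3S,4R,5R,9S,10R)-4-(3-hydroxy-3-methylbutyl)-9-(iodomethyl)-4,10-dimethyl-8-methylidene-3-(triethylsilyloxy)-cis-decalin | C=C1CC[C@H]2[C@@](C)(CCC(C)(C)O)[C@@H](O[Si](CC)(CC)CC)CC[C@@]2(C)[C@H]1CI | intermediate
30 | (3S,4R,5R,9S,10R)-4-(3-formyloxy-3-methylbutyl)-9-(iodomethyl)-4,10-dimethyl-8-methylidene-3-(triethylsilyloxy)-cis-decalin | C=C1CC[C@H]2[C@@](C)(CCC(C)(C)OC=O)[C@@H](O[Si](CC)(CC)CC)CC[C@@]2(C)[C@H]1CI | intermediate
31 | malonyl dichloride | O=C(Cl)CC(=O)Cl | starting material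
32 | methyl 4-hydroxy-2-methyl-6-oxo-6H-pyran-3-carboxylate | COC(=O)C1=C(C)OC(=O)C=C1O | intermediate
33 | methyl 6-methoxy-2-methyl-4-oxo-4H-pyran-3-carboxylate | COC(=O)C1=C(C)OC(OC)=CC1=O | intermediate
34 | methyl 5-bromo-6-methoxy-2-methyl-4-oxo-4H-pyran-3-carboxylate | COC(=O)C1=C(C)OC(OC)=C(Br)C1=O | intermediate
35 | C11 alkylzinc iodide from 30 | C=C1CC[C@H]2[C@@](C)(CCC(C)(C)OC=O)[C@@H](O[Si](CC)(CC)CC)CC[C@@]2(C)[C@H]1C[Zn]I | intermediate (not isolated)
36 | methyl 5-{[(3S,4R,5R,9S,10S)-4-(3-formyloxy-3-methylbutyl)-4,10-dimethyl-8-methylidene-3-(triethylsilyloxy)-cis-decalin-9-yl]methyl}-6-methoxy-2-methyl-4-oxo-4H-pyran-3-carboxylate | C=C1CC[C@H]2[C@@](C)(CCC(C)(C)OC=O)[C@@H](O[Si](CC)(CC)CC)CC[C@@]2(C)[C@H]1Cc1c(OC)oc(C)c(C(=O)OC)c1=O | intermediate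
37 | methyl 5-{[(3S,4R,5R,9S,10S)-4-(3-formyloxy-3-methylbutyl)-3-hydroxy-4,10-dimethyl-8-methylidene-cis-decalin-9-yl]methyl}-6-methoxy-2-methyl-4-oxo-4H-pyran-3-carboxylate | C=C1CC[C@H]2[C@@](C)(CCC(C)(C)OC=O)[C@@H](O)CC[C@@]2(C)[C@H]1Cc1c(OC)oc(C)c(C(=O)OC)c1=O | target

**Step count**
Total: 26 steps. Longest linear sequence: 23 steps (steps 1–21, 25, 26); the pyranone branch is steps 22–24.

**Steps most likely to fail**

1. Step 14. The cascade may stop after ring A, because ring B has to close with the C5–C6 bond axial. The C10 cation could then lose a proton or be captured without facial control, which would erode the cis ring fusion. Protodesilylation of the allylsilane or ionisation of the tertiary benzoate may also compete. Fallback, from compound 16 back to compound 23: SnCl4 in CH2Cl2 at −78 °C lets the enol of the β-keto ester end the same epoxide-initiated cascade and should give the cis-fused 3-hydroxy-8-oxo decalin 9-carboxylate F1, whose C9 centre can equilibrate to the equatorial ester. Methylenation with Zn, CH2Br2 and TiCl4 (Lombardo reagent) gives the 8-methylidene ester F2. i-Bu2AlH at −78 °C reduces the methyl ester to the 3-epi C3,C11 diol F3, and t-BuPh2SiCl with imidazole silylates only the primary hydroxyl, which is compound 23.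

2. Step 25. Zinc insertion at the β-branched primary iodide may be slow, the alkylzinc may be lost by β-hydride elimination or protonation, and the 2′-methoxy group of the pyranone may be attacked. Fallback, from compound 29 back to compound 36: Me3NO in DMSO (Kornblum–Ganem oxidation) turns the iodide into the C11 aldehyde F4. The pyranonylmagnesium reagent made from 34 with i-PrMgCl·LiCl at −40 °C adds to it to give the C11 carbinol F5 (both epimers are used). 1,1′-Thiocarbonyldiimidazole gives the imidazole-1-carbothioate F6, and Bu3SnH with azobisisobutyronitrile in toluene at 80 °C (Barton–McCombie deoxygenation) gives the C11-methylene tertiary alcohol F7. Formylation as in step 21 then gives compound 36.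

3. Step 6. The dioxirane may not discriminate fully between the two trisubstituted olefins, and the enantioselectivity may be eroded. Fallback, from compound 2 back to compound 10: Sharpless asymmetric epoxidation (Ti(OiPr)4, D-(−)-diethyl tartrate, t-BuOOH, 4 Å molecular sieves, CH2Cl2, −20 °C) can only touch the olefin next to the free hydroxyl and should give the (2R,3R)-epoxy alcohol F8. I2, PPh3 and imidazole give the epoxy iodide F9. The lithium enolate of tert-butyl acetate displaces iodide to give the epoxy tert-butyl ester F10, MeLi as in step 4 gives the epoxy diol F11, and double benzoylation as in step 5 gives compound 10.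

Further compounds
F1 | step 14 | methyl ester of the cis-fused 4-(3-benzoyloxy-3-methylbutyl)-3-hydroxy-4,10-dimethyl-8-oxodecalin-9-carboxylic acid (configuration as in 23) | O=C1CC[C@H]2[C@@](C)(CCC(C)(C)OC(=O)c3ccccc3)[C@H](O)CC[C@@]2(C)[C@H]1C(=O)OC
F2 | step 14 | 8-methylidene analogue of F1 | C=C1CC[C@H]2[C@@](C)(CCC(C)(C)OC(=O)c3ccccc3)[C@H](O)CC[C@@]2(C)[C@H]1C(=O)OC
F3 | step 14 | 3-epi C3,C11 diol (23 without the silyl group) | C=C1CC[C@H]2[C@@](C)(CCC(C)(C)OC(=O)c3ccccc3)[C@H](O)CC[C@@]2(C)[C@H]1CO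
F4 | step 25 | C11 aldehyde from 29 (tertiary alcohol, 3-O-triethylsilyl) | C=C1CC[C@H]2[C@@](C)(CCC(C)(C)O)[C@@H](O[Si](CC)(CC)CC)CC[C@@]2(C)[C@H]1C=O
F5 | step 25 | C11 carbinol carrying the pyranone (C11 epimers) | C=C1CC[C@H]2[C@@](C)(CCC(C)(C)O)[C@@H](O[Si](CC)(CC)CC)CC[C@@]2(C)[C@H]1C(O)c1c(OC)oc(C)c(C(=O)OC)c1=O
F6 | step 25 | O-C11 imidazole-1-carbothioate of F5 | C=C1CC[C@H]2[C@@](C)(CCC(C)(C)O)[C@@H](O[Si](CC)(CC)CC)CC[C@@]2(C)[C@H]1C(OC(=S)n1ccnc1)c1c(OC)oc(C)c(C(=O)OC)c1=O
F7 | step 25 | C11-methylene tertiary alcohol (36 without the formyl group) | C=C1CC[C@H]2[C@@](C)(CCC(C)(C)O)[C@@H](O[Si](CC)(CC)CC)CC[C@@]2(C)[C@H]1Cc1c(OC)oc(C)c(C(=O)OC)c1=O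
F8 | step 6 | (2Z)-5-[(2R,3R)-3-(hydroxymethyl)-3-methyloxiran-2-yl]-3-methylpent-2-en-1-yl acetate | CC(=O)OC/C=C(/C)CC[C@H]1O[C@]1(C)CO
F9 | step 6 | epoxy iodide from F8 (CH2I in place of CH2OH) | CC(=O)OC/C=C(/C)CC[C@H]1O[C@]1(C)CI
F10 | step 6 | tert-butyl 3-[(2R,3R)-3-[(3Z)-5-acetoxy-3-methylpent-3-en-1-yl]-2-methyloxiran-2-yl]propanoate | CC(=O)OC/C=C(/C)CC[C@H]1O[C@]1(C)CCC(=O)OC(C)(C)C
F11 | step 6 | epoxy diol: (2Z)-5-[(2R,3R)-3-(3-hydroxy-3-methylbutyl)-3-methyloxiran-2-yl]-3-methylpent-2-en-1-ol | OC/C=C(/C)CC[C@H]1O[C@]1(C)CCC(C)(C)O
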